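The route rests on disconnecting the two bonds at ring B's vicinal stereocentres, C4–C5 and C10–C1 (abietane numbering), so that C5 and C10 become the β- and α-carbons of achiral 2-methylcyclohex-2-en-1-one 1, whose carbonyl is the later C9. In one flask, copper-catalysed asymmetric addition of isopropenylmagnesium bromide 2 and Michael trapping by tert-butyl acrylate 3 of the resulting magnesium enolate 4 form both bonds and both stereocentres, trans, giving keto ester 5. The C9 ketone then carries ring C: alkenyl iodide, squarate-based Moore benzannulation, late oxidation at C7 and unmasking of the hydroquinone.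

Key step: step 1

Remark (assumption): atom labels follow abietane numbering (C7 ketone, C5 isopropenyl-bearing CH, C10 quaternary carbon, C8/C9 ring fusion, C11–C14 the remaining arene carbons); the sense of induction in step 1 is taken to be selectable through the antipode of the phosphoramidite, both antipodes being commercial.

Step 1
Reactants: 1 2-methylcyclohex-2-en-1-one; 2 isopropenylmagnesium bromide; 3 tert-butyl acrylate
Product: 5 tert-butyl 3-[(1S,6S)-1-methyl-2-oxo-6-(prop-1-en-2-yl)cyclohexyl]propanoate, via magnesium enolate 4 (not isolated)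
Conditions: CuBr·SMe2 (5 mol %), (1,1′-binaphthalene-2,2′-diyl) N,N-bis(1-phenylethyl)phosphoramidite (antipode for Re-face delivery, 10 mol %), tBuOMe, −78 °C, slow addition of 2 (1.1 equiv, solution in 2-methyltetrahydrofuran); then DMPU, 3 (1.3 equiv), −78 → −20 °C; aq. NH4Cl
Reagents that add atoms: none
Why: Transmetalation of 2 onto the ligated copper bromide gives a chiral alkenylcuprate that binds the enone as a π-complex, adds oxidatively at C5 to a trivalent copper intermediate and reductively eliminates the C4–C5 bond, which leaves the regiodefined, fully substituted magnesium enolate 4; this enolate then adds through C10 to the β-carbon of 3 (Michael addition, bond C10–C1) and the ester enolate formed is protonated on work-up. The closest known reaction type is the copper-catalysed asymmetric conjugate addition of Grignard reagents to 2-methylcyclohexenone with trapping of the magnesium enolate by a carbon electrophile (tandem vicinal difunctionalization), here with a Michael acceptor as the trap. No ring is closed. C5 is set by the chiral ligand (reagent control, Re-face delivery to the β-carbon), and C10 is set by the substrate, because allylic 1,2-strain with the C20 methyl group places the C5 isopropenyl group pseudoaxial so that the acrylate must approach the opposite face, giving chain trans and methyl cis to isopropenyl. The step needs 1,4- over 1,2-addition, which copper catalysis with slow addition of 2 at −78 °C in a weakly coordinating ether secures, C-alkylation at C10 only, which follows because no proton source is present to move the enolate toward C8, and mono-addition, which the bulky tert-butyl ester, a small excess of 3 and the low temperature favour.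

Step 2
Reactants: 5 tert-butyl 3-[(1S,6S)-1-methyl-2-oxo-6-(prop-1-en-2-yl)cyclohexyl]propanoate
Product: 6 tert-butyl 3-[(1S,6S)-2-hydrazinylidene-1-methyl-6-(prop-1-en-2-yl)cyclohexyl]propanoate
Conditions: N2H4·H2O (10 equiv), Et3N, EtOH, 80 °C
Reagents that add atoms: hydrazine (used as the hydrate), NN
Why: Hydrazone formation (carbonyl condensation) with excess hydrazine is the standard first stage of the Barton vinyl iodide synthesis and works on ketones flanked by a quaternary carbon, while the tert-butyl ester resists hydrazinolysis and neither stereocentre can epimerize (C10 carries no hydrogen and C5 is not α to the carbonyl).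

Step 3
Reactants: 6 tert-butyl 3-[(1S,6S)-2-hydrazinylidene-1-methyl-6-(prop-1-en-2-yl)cyclohexyl]propanoate
Product: 7 tert-butyl 3-[(1S,6S)-2-iodo-1-methyl-6-(prop-1-en-2-yl)cyclohex-2-en-1-yl]propanoate
Conditions: I2 (2.5 equiv), 1,1,3,3-tetramethylguanidine, THF, 0 °C → rt
Reagents that add atoms: iodine, [I][I]
Why: In the Barton vinyl iodide synthesis iodine oxidizes the hydrazone to the diazoalkane, iodination and loss of N2 give an α-iodo cation that can lose a proton only from C8 because C10 is quaternary, so a single alkenyl iodide should form while the isolated isopropenyl group is left alone under the basic conditions.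

Step 4
Reactants: 8 dimethyl squarate; 9 isopropylmagnesium chloride
Product: 11 3-methoxy-4-(propan-2-yl)cyclobut-3-ene-1,2-dione, via chloromagnesium alkoxide 10 (not isolated)
Conditions: THF, −78 °C; then 6 M HCl, 0 °C → rt
Reagents that add atoms: water, O
Why: 1,2-Addition of the Grignard reagent to one squarate carbonyl followed by acid-promoted ionization of the tertiary alcohol, capture of the methoxy-stabilized cation by water and loss of methanol (1,3-carbonyl transposition) is the standard way to 3-alkyl-4-alkoxycyclobutenediones.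

Step 5
Reactants: 7 tert-butyl 3-[(1S,6S)-2-iodo-1-methyl-6-(prop-1-en-2-yl)cyclohex-2-en-1-yl]propanoate; 11 3-methoxy-4-(propan-2-yl)cyclobut-3-ene-1,2-dione
Product: 13 tert-butyl 3-[(1S,6S)-2-[1-hydroxy-2-methoxy-4-oxo-3-(propan-2-yl)cyclobut-2-en-1-yl]-1-methyl-6-(prop-1-en-2-yl)cyclohex-2-en-1-yl]propanoate, via alkenyllithium 12 (not isolated)
Conditions: tBuLi (2.0 equiv), THF/Et2O/pentane, −100 °C, 5 min; then 11 (1.2 equiv), −100 → −78 °C; aq. NH4Cl at −78 °C
Reagents that add atoms: none
Why: Iodine–lithium exchange is complete within minutes at −100 °C, where a tert-butyl ester is tolerated, and the alkenyllithium then undergoes 1,2-addition to the more electrophilic carbonyl of 11 (the one next to the methoxy-bearing carbon and not part of the vinylogous ester), which is the regiochemistry that later puts OMe on C12 and isopropyl on C13, the new carbinol centre being formed as an inconsequential mixture.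

Step 6
Reactants: 13 tert-butyl 3-[(1S,6S)-2-[1-hydroxy-2-methoxy-4-oxo-3-(propan-2-yl)cyclobut-2-en-1-yl]-1-methyl-6-(prop-1-en-2-yl)cyclohex-2-en-1-yl]propanoate
Product: 17 tert-butyl 3-[(1S,2S)-5,7,8-trimethoxy-1-methyl-6-(propan-2-yl)-2-(prop-1-en-2-yl)-1,2,3,4-tetrahydronaphthalen-1-yl]propanoate, via dienylketene 14 (not isolated), via cyclohexadienone 15 (not isolated), via hydroquinone 16 (not isolated)
Conditions: degassed toluene, 110 °C; then DMF, Cs2CO3, MeI, 40 °C, argon
Reagents that add atoms: iodomethane, CI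
Why: In the Moore rearrangement conrotatory 4π ring opening with the hydroxyl group rotating outward gives the dienylketene, 6π electrocyclization onto C8 and tautomerization close ring C as the hydroquinone, and Williamson methylation in the same flask protects it before air can oxidize it, with C5 and C10 untouched.

Step 7
Reactants: 17 tert-butyl 3-[(1S,2S)-5,7,8-trimethoxy-1-methyl-6-(propan-2-yl)-2-(prop-1-en-2-yl)-1,2,3,4-tetrahydronaphthalen-1-yl]propanoate
Product: 18 tert-butyl 3-[(1S,2S)-5,7,8-trimethoxy-1-methyl-4-oxo-6-(propan-2-yl)-2-(prop-1-en-2-yl)-1,2,3,4-tetrahydronaphthalen-1-yl]propanoate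
Conditions: DDQ (2.5 equiv), 1,4-dioxane/H2O (10:1), rt
Reagents that add atoms: water, O
Why: DDQ benzylic oxidation in aqueous medium should abstract hydride from C7, whose cation is held coplanar with the arene and stabilized by the para C12 and ortho C14 methoxy groups, after which water capture and oxidation of the benzylic alcohol give the aryl ketone, whereas the isopropyl methine is twisted out of conjugation by its two ortho neighbours, C10 has no hydrogen and the isolated 1,1-disubstituted alkene does not react with DDQ.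

Step 8
Reactants: 18 tert-butyl 3-[(1S,2S)-5,7,8-trimethoxy-1-methyl-4-oxo-6-(propan-2-yl)-2-(prop-1-en-2-yl)-1,2,3,4-tetrahydronaphthalen-1-yl]propanoate
Product: 19 3-[(1S,2S)-5,7,8-trimethoxy-1-methyl-4-oxo-6-(propan-2-yl)-2-(prop-1-en-2-yl)-1,2,3,4-tetrahydronaphthalen-1-yl]propanoic acid
Conditions: TMSOTf, 2,6-lutidine, CH2Cl2, 0 °C → rt; aq. citric acid
Reagents that add atoms: none
Why: Silyl-triflate-mediated tert-butyl ester cleavage (loss of isobutene to the trimethylsilyl ester, hydrolysed on work-up) runs under lutidine-buffered, non-protic conditions, so the isopropenyl group is not protonated, the aryl methyl ethers stay and any silyl enol ether formed at C6–C7 reverts to the ketone on work-up.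

Step 9
Reactants: 19 3-[(1S,2S)-5,7,8-trimethoxy-1-methyl-4-oxo-6-(propan-2-yl)-2-(prop-1-en-2-yl)-1,2,3,4-tetrahydronaphthalen-1-yl]propanoic acid
Product: 21 3-[(1S,2S)-5,8-dihydroxy-7-methoxy-1-methyl-4-oxo-6-(propan-2-yl)-2-(prop-1-en-2-yl)-1,2,3,4-tetrahydronaphthalen-1-yl]propanoic acid, via quinone 20 (not isolated)
Conditions: (NH4)2Ce(NO3)6 (2.5 equiv), MeCN/H2O, 0 °C; then aq. Na2S2O4, EtOAc, argon
Reagents that add atoms: water, O
Why: Oxidative demethylation with (NH4)2Ce(NO3)6 should convert the para-related C11/C14 dimethoxy pair into the p-quinone and leave the C12 methoxy group as a vinylogous ester, and dithionite reduction in the work-up returns the hydroquinone, which is stabilized by the hydrogen bond from the C14 hydroxyl group to the C7 ketone.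

Compound list
1 | 2-methylcyclohex-2-en-1-one | CC1=CCCCC1=O | starting material
2 | isopropenylmagnesium bromide (prop-1-en-2-ylmagnesium bromide) | C=C(C)[Mg]Br | starting material
3 | tert-butyl acrylate (tert-butyl prop-2-enoate) | C=CC(=O)OC(C)(C)C | starting material
4 | bromomagnesium (3S)-2-methyl-3-(prop-1-en-2-yl)cyclohex-1-en-1-olate | C=C(C)[C@@H]1CCCC(O[Mg]Br)=C1C | intermediate (not isolated)
5 | tert-butyl 3-[(1S,6S)-1-methyl-2-oxo-6-(prop-1-en-2-yl)cyclohexyl]propanoate | C=C(C)[C@@H]1CCCC(=O)[C@@]1(C)CCC(=O)OC(C)(C)C | intermediate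
6 | tert-butyl 3-[(1S,6S)-2-hydrazinylidene-1-methyl-6-(prop-1-en-2-yl)cyclohexyl]propanoate | C=C(C)[C@@H]1CCCC(=NN)[C@@]1(C)CCC(=O)OC(C)(C)C | intermediate
7 | tert-butyl 3-[(1S,6S)-2-iodo-1-methyl-6-(prop-1-en-2-yl)cyclohex-2-en-1-yl]propanoate | C=C(C)[C@@H]1CCC=C(I)[C@@]1(C)CCC(=O)OC(C)(C)C | intermediate
8 | dimethyl squarate (3,4-dimethoxycyclobut-3-ene-1,2-dione) | COC1=C(OC)C(=O)C1=O | starting material
9 | isopropylmagnesium chloride | CC(C)[Mg]Cl | starting material
10 | chloromagnesium alkoxide of 4-hydroxy-2,3-dimethoxy-4-(propan-2-yl)cyclobut-2-en-1-one (racemic) | COC1=C(OC)C(O[Mg]Cl)(C(C)C)C1=O | intermediate (not isolated)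
11 | 3-methoxy-4-(propan-2-yl)cyclobut-3-ene-1,2-dione | COC1=C(C(C)C)C(=O)C1=O | intermediate
12 | tert-butyl 3-[(1S,6S)-2-lithio-1-methyl-6-(prop-1-en-2-yl)cyclohex-2-en-1-yl]propanoate | C=C(C)[C@@H]1CCC=C([Li])[C@@]1(C)CCC(=O)OC(C)(C)C | intermediate (not isolated)
13 | tert-butyl 3-[(1S,6S)-2-[1-hydroxy-2-methoxy-4-oxo-3-(propan-2-yl)cyclobut-2-en-1-yl]-1-methyl-6-(prop-1-en-2-yl)cyclohex-2-en-1-yl]propanoate (both configurations at the carbinol carbon) | C=C(C)[C@@H]1CCC=C(C2(O)C(OC)=C(C(C)C)C2=O)[C@@]1(C)CCC(=O)OC(C)(C)C | intermediate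
14 | tert-butyl 3-[(1S,6S)-2-[(1Z)-1-hydroxy-2-methoxy-4-oxo-3-(propan-2-yl)buta-1,3-dien-1-yl]-1-methyl-6-(prop-1-en-2-yl)cyclohex-2-en-1-yl]propanoate (dienylketene) | C=C(C)[C@@H]1CCC=C(/C(O)=C(OC)\C(C(C)C)=C=O)[C@@]1(C)CCC(=O)OC(C)(C)C | intermediate (not isolated)
15 | tert-butyl 3-[(1S,2S)-8-hydroxy-7-methoxy-1-methyl-5-oxo-6-(propan-2-yl)-2-(prop-1-en-2-yl)-1,2,3,4,4a,5-hexahydronaphthalen-1-yl]propanoate (4a-epimers) | C=C(C)[C@@H]1CCC2C(=O)C(C(C)C)=C(OC)C(O)=C2[C@@]1(C)CCC(=O)OC(C)(C)C | intermediate (not isolated)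
16 | tert-butyl 3-[(1S,2S)-5,8-dihydroxy-7-methoxy-1-methyl-6-(propan-2-yl)-2-(prop-1-en-2-yl)-1,2,3,4-tetrahydronaphthalen-1-yl]propanoate | C=C(C)[C@@H]1CCc2c(O)c(C(C)C)c(OC)c(O)c2[C@@]1(C)CCC(=O)OC(C)(C)C | intermediate (not isolated)
17 | tert-butyl 3-[(1S,2S)-5,7,8-trimethoxy-1-methyl-6-(propan-2-yl)-2-(prop-1-en-2-yl)-1,2,3,4-tetrahydronaphthalen-1-yl]propanoate | C=C(C)[C@@H]1CCc2c(OC)c(C(C)C)c(OC)c(OC)c2[C@@]1(C)CCC(=O)OC(C)(C)C | intermediate
18 | tert-butyl 3-[(1S,2S)-5,7,8-trimethoxy-1-methyl-4-oxo-6-(propan-2-yl)-2-(prop-1-en-2-yl)-1,2,3,4-tetrahydronaphthalen-1-yl]propanoate | C=C(C)[C@@H]1CC(=O)c2c(OC)c(C(C)C)c(OC)c(OC)c2[C@@]1(C)CCC(=O)OC(C)(C)C | intermediate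
19 | 3-[(1S,2S)-5,7,8-trimethoxy-1-methyl-4-oxo-6-(propan-2-yl)-2-(prop-1-en-2-yl)-1,2,3,4-tetrahydronaphthalen-1-yl]propanoic acid | C=C(C)[C@@H]1CC(=O)c2c(OC)c(C(C)C)c(OC)c(OC)c2[C@@]1(C)CCC(=O)O | intermediate
20 | 3-[(1S,2S)-7-methoxy-1-methyl-4,5,8-trioxo-6-(propan-2-yl)-2-(prop-1-en-2-yl)-1,2,3,4,5,8-hexahydronaphthalen-1-yl]propanoic acid (quinone) | C=C(C)[C@@H]1CC(=O)C2=C(C(=O)C(OC)=C(C(C)C)C2=O)[C@@]1(C)CCC(=O)O | intermediate (not isolated)
21 | 3-[(1S,2S)-5,8-dihydroxy-7-methoxy-1-methyl-4-oxo-6-(propan-2-yl)-2-(prop-1-en-2-yl)-1,2,3,4-tetrahydronaphthalen-1-yl]propanoic acid (CNP0249049.1) | C=C(C)[C@@H]1CC(=O)c2c(O)c(C(C)C)c(OC)c(O)c2[C@@]1(C)CCC(=O)O | target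

Total step count: 9 (eight in the main line and one for dione 11).
Longest linear sequence: 8 steps (1 → 5 → 6 → 7 → 13 → 17 → 18 → 19 → 21).

Steps most likely to fail

Step 1. The fully substituted magnesium enolate may alkylate too slowly, the first adduct may go on to add more acrylate (chain growth, or a second Michael addition at C8 after proton transfer), and facial discrimination for an α-branched alkenyl Grignard reagent may be modest. Fallback, setting out from 1 and 2 and returning at 5: the two bonds would be made in separate operations. The same copper–phosphoramidite conjugate addition, quenched with aq. NH4Cl at −78 °C, should give (3R)-2-methyl-3-(prop-1-en-2-yl)cyclohexan-1-one F1 as a mixture of C2 epimers. A base-catalysed Michael addition under thermodynamic control (KOtBu 0.2 equiv, tBuOH/THF, 3, 0 °C → rt) then engages the more substituted enolate at C10 on the face anti to the isopropenyl group and should deliver 5; the C2 centre of F1 is erased in the planar enolate, so its epimer ratio does not matter.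

Step 5. The alkenyllithium may be lost before it meets 11, by attack on the ester carbonyl through a five-membered transition state or by proton transfer from the ester α-methylene, and addition of so hindered a nucleophile may be slow. Fallback, setting out from 7 and returning at 19: the ester is removed before the organometallic step. TMSOTf/2,6-lutidine would convert 7 into 3-[(1S,6S)-2-iodo-1-methyl-6-(prop-1-en-2-yl)cyclohex-2-en-1-yl]propanoic acid F2. With tBuLi (3 equiv, −100 °C, the first equivalent forming the lithium carboxylate, which is inert to the alkenyllithium at that temperature) and then 11, this should give 3-[(1S,6S)-2-[1-hydroxy-2-methoxy-4-oxo-3-(propan-2-yl)cyclobut-2-en-1-yl]-1-methyl-6-(prop-1-en-2-yl)cyclohex-2-en-1-yl]propanoic acid F3. Thermolysis and Cs2CO3/MeI as in step 6, which also esterify the acid, would give methyl 3-[(1S,2S)-5,7,8-trimethoxy-1-methyl-6-(propan-2-yl)-2-(prop-1-en-2-yl)-1,2,3,4-tetrahydronaphthalen-1-yl]propanoate F4. DDQ in wet dioxane as in step 7 would give methyl 3-[(1S,2S)-5,7,8-trimethoxy-1-methyl-4-oxo-6-(propan-2-yl)-2-(prop-1-en-2-yl)-1,2,3,4-tetrahydronaphthalen-1-yl]propanoate F5, and LiOH in THF/H2O returns keto acid 19.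

Step 9. Oxidative demethylation of an acyl-deactivated trimethoxyarene may partition between p- and o-quinone formation, the electrophilic acylquinone may be attacked by water or by the tethered acid before it is reduced, and the hydroquinone may reoxidize during isolation. Fallback, setting out from 13 and returning at 21: the hydroquinone is protected with groups that come off without an oxidant. Thermolysis of 13 as in step 6, followed in the same flask by NaH and MOMCl in DMF at 0 °C, should give tert-butyl 3-[(1S,2S)-7-methoxy-5,8-bis(methoxymethoxy)-1-methyl-6-(propan-2-yl)-2-(prop-1-en-2-yl)-1,2,3,4-tetrahydronaphthalen-1-yl]propanoate F6. DDQ in wet dioxane as in step 7 would give tert-butyl 3-[(1S,2S)-7-methoxy-5,8-bis(methoxymethoxy)-1-methyl-4-oxo-6-(propan-2-yl)-2-(prop-1-en-2-yl)-1,2,3,4-tetrahydronaphthalen-1-yl]propanoate F7. Excess TMSOTf with 2,2′-bipyridyl in CH2Cl2 (0 °C → rt), followed by water, should then exchange both aryl methoxymethyl ethers and the tert-butyl ester for hydrolytically labile trimethylsilyl groups and release 21 without protic acid or oxidant.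

Further compounds
F1 | step 1 | (3R)-2-methyl-3-(prop-1-en-2-yl)cyclohexan-1-one (C2 epimers) | C=C(C)[C@@H]1CCCC(=O)C1C
F2 | step 5 | 3-[(1S,6S)-2-iodo-1-methyl-6-(prop-1-en-2-yl)cyclohex-2-en-1-yl]propanoic acid | C=C(C)[C@@H]1CCC=C(I)[C@@]1(C)CCC(=O)O
F3 | step 5 | 3-[(1S,6S)-2-[1-hydroxy-2-methoxy-4-oxo-3-(propan-2-yl)cyclobut-2-en-1-yl]-1-methyl-6-(prop-1-en-2-yl)cyclohex-2-en-1-yl]propanoic acid | C=C(C)[C@@H]1CCC=C(C2(O)C(OC)=C(C(C)C)C2=O)[C@@]1(C)CCC(=O)O
F4 | step 5 | methyl 3-[(1S,2S)-5,7,8-trimethoxy-1-methyl-6-(propan-2-yl)-2-(prop-1-en-2-yl)-1,2,3,4-tetrahydronaphthalen-1-yl]propanoate | C=C(C)[C@@H]1CCc2c(OC)c(C(C)C)c(OC)c(OC)c2[C@@]1(C)CCC(=O)OC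
F5 | step 5 | methyl 3-[(1S,2S)-5,7,8-trimethoxy-1-methyl-4-oxo-6-(propan-2-yl)-2-(prop-1-en-2-yl)-1,2,3,4-tetrahydronaphthalen-1-yl]propanoate | C=C(C)[C@@H]1CC(=O)c2c(OC)c(C(C)C)c(OC)c(OC)c2[C@@]1(C)CCC(=O)OC
F6 | step 9 | tert-butyl 3-[(1S,2S)-7-methoxy-5,8-bis(methoxymethoxy)-1-methyl-6-(propan-2-yl)-2-(prop-1-en-2-yl)-1,2,3,4-tetrahydronaphthalen-1-yl]propanoate | C=C(C)[C@@H]1CCc2c(OCOC)c(C(C)C)c(OC)c(OCOC)c2[C@@]1(C)CCC(=O)OC(C)(C)C
F7 | step 9 | tert-butyl 3-[(1S,2S)-7-methoxy-5,8-bis(methoxymethoxy)-1-methyl-4-oxo-6-(propan-2-yl)-2-(prop-1-en-2-yl)-1,2,3,4-tetrahydronaphthalen-1-yl]propanoate | C=C(C)[C@@H]1CC(=O)c2c(OCOC)c(C(C)C)c(OC)c(OCOC)c2[C@@]1(C)CCC(=O)OC(C)(C)C
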